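## Structural features

The target is a biflavonoid of the 5-deoxy series. A flavan-3-ol (rings A, C and B; 7-hydroxy ring A, pyrogallol ring B) is bonded through its C4 to C8 of a dihydroflavonol (rings D, F and E; pyrogallol ring E), so ring D is both the aryl group on the upper C4 and the benzo ring of the lower chromanone. There are five stereocentres in two blocks: upper C2 (R), C3 (S) and C4 (S) are contiguous in ring C in the 2,3-trans-3,4-trans (2,4-cis) arrangement, and lower C2 (R) and C3 (R) are contiguous and trans in ring F. Ring D separates the blocks, so each must be set in the absolute sense. Rings C and F share the same (2R)-2-aryl-3-oxychroman core with the same spatial arrangement of aryl group and oxygen, so one chiral three-carbon unit can serve both halves. The fragile groups are the two pyrogallol rings (autoxidation, worse in base), ring F (C3 is α to the ketone; base epimerises it or opens the ring to a chalcone), and the benzylic C2–O and C4–C8 bonds (acid). The real difficulty is the bond from upper C4 to lower C8: C8 lies between the two oxygens of ring D (on C7 and C8a), a position that electrophilic substitution of a resorcinol avoids in favour of C6, and it is the most crowded carbon of the molecule. The key step uses the fact that ring D carries four contiguous substituents (the acyl carbon on C4a, oxygen on C8a, upper C4 on C8, oxygen on C7) followed by two unsubstituted carbons (C6, C5). This acylresorcinol pattern is the retron of a [4+2] benzannulation in which C8a–C8–C7–C6 come from a 1,3-dioxygenated diene carrying the upper unit on its central carbon and C4a–C5 from a terminal ynone.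

## Logic of the disconnections

**29 ⇒ 28.** The nine benzyl–oxygen bonds are cut last. Benzyl ethers survive every earlier step and leave under neutral hydrogenolysis, which the pyrogallols and ring F tolerate. The gain is that all polar groups but one are masked by one kind of ether. The demand is that no other protecting group remains at this stage and that the catalyst spares the ketone and the cyclic benzylic ethers.

**28 ⇒ 27.** Lower O1–C2 (ring F) is cut. C2 is benzylic and its oxygen is the chelated phenol oxygen on C8a, so the ring can be closed by displacement at an acyclic carbinol of opposite configuration. The gain is an acyclic α-benzyloxy-β-hydroxy ketone whose two stereocentres are those of a syn aldol. The demand is clean inversion at a benzylic carbon without enolisation of the ketone.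

**27 ⇒ 26.** One O–Si bond is cut. The carbinol has to be masked while the ynone is present (a free hydroxyl would add to the triple bond) and during the cycloaddition. The demand is removal without base, since the β-hydroxy ketone is open to retro-aldol cleavage.

**26 ⇒ 24 + 12 (key).** Lower C4a–C8a and C5–C6 are cut, which removes ring D altogether. The awkward aryl–C4 bond becomes a bond from upper C4 to the central carbon of an open-chain diene, so no substitution on a resorcinol is needed and the lower side chain arrives with the ring. The gain is two halves of similar size and no new stereocentre. The demand is one orientation of addition, neutral conditions, and tolerance of a bulky group on the central diene carbon.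

**24 ⇒ 22 (through 23).** Two O–Si bonds are cut. The diene is the bis(silyl enol ether) of a 2-substituted acetoacetate. The demand is enolisation on both sides of the ketone next to a congested carbon, and handling without moisture.

**22 ⇒ 21 + 13.** The bond from upper C4 to the acetoacetate carbon is cut. C4 is benzylic, ortho to the ring oxygen and para to the ring A ether oxygen, so its cation forms easily and the enol of 13 attacks through its central carbon. This sets C4. The demand is attack anti to the C3 benzyloxy group and suppression of arylation by ring A of a second molecule.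

**21 ⇒ 20.** The C4–H bond is cut. The ketone is the source of the leaving group, so the oxygen that ring construction leaves at C4 is used directly. The carbinol configuration does not matter.

**20 ⇒ 19 ⇒ 18 ⇒ 17.** Upper O1–C2 (ring C), one O–Si bond and the ring A benzyl–oxygen bond are cut. Ring C is opened exactly as ring F is in 28 ⇒ 27. The demand is mono-benzylation at the non-chelated phenol and again inversion at the benzylic carbinol.

**17 ⇒ 12 + 15; 15 ⇒ 14 ⇒ 13.** Upper C4a–C8a and C5–C6 of ring A are cut by the same benzannulation, now with the unsubstituted diene. The gain is that both halves come from the single chiral building block 12, and the cycloaddition and ring closure are rehearsed on a simple case. The demand is the same regiochemistry as in the key step.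

**12 ⇒ 9 + 10; 9 ⇒ 8 ⇒ 7.** The acyl–alkyne bond, one O–Si bond and the amide C–N bond are cut. The N-methoxy-N-methyl amide stops the acetylide at the ketone stage. The demand is that the α-stereocentre is not enolised.

**7 ⇒ 3 + 4; 3 ⇒ 1 + 2.** The Cα–Cβ bond is cut. An auxiliary-controlled syn glycolate aldol sets both stereocentres in one step, and the α-oxygen arrives already benzylated, so the two oxygens never have to be told apart later. The demand is the enolate geometry and facial control supplied by the boron enolate of the (R)-auxiliary.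

## Other disconnections considered

**Alternative 1:** The cut is upper O1–C2 and C3–C4 (ring C). In the forward step a chiral phosphoric acid would dehydrate the ring A o-hydroxybenzhydrol A1 to its o-quinone methide, which would add the (E)-β-silylstyrene A2 in a hetero-[4+2] to give the 3-silyl-4-arylflavan A3. Tamao–Fleming oxidation (retention) would then reveal the C3 hydroxyl. Ring D would be acylated by ortho-lithiation and reaction with 9, and ring F closed as in the chosen plan.
- In favour: one catalytic step would set all three upper stereocentres. The E geometry of A2 gives 2,3-trans and endo approach gives 2,4-cis, which is the required pattern. The aryl group and the β-silicon effect both direct oxygen to the benzylic carbon. Ring D enters as a symmetric resorcinol diether, so the regiochemical question at C8 does not arise; on this point it equals the chosen plan.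
- Against: the β-silyl cation may lose silicon (ipso substitution) instead of closing the ring. Enantiocontrol with a 2,6-dioxygenated aryl group on the methide is uncertain. The oxidation of a hindered secondary silane and the late lithiation and acylation of ring D next to a crowded diarylmethine are demanding.
- Comparison: on step economy and on catalytic stereocontrol of the upper unit it is the better plan (about a dozen steps in the longest line against 16). On mechanism it carries two non-routine steps against one congested cycloaddition. On structure the chosen plan delivers ring D with the complete lower side chain in place, where the alternative must still attach it.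

**Alternative 2:** The cut is lower C4–C4a. Bromine–lithium exchange (n-BuLi) on the bromo aryl ether A4 would give an aryllithium at C4a that attacks the tethered N-methoxy-N-methyl amide (6-exo-trig Parham cycloacylation) to give the fully benzylated target A5.
- In favour: ketone and ring F form together, the amide prevents over-addition, and A5 is one hydrogenolysis from the target. In this respect it is better than the chosen plan, which needs three steps after its key step.
- Against: the cut does not touch the C4–C8 bond. A4 needs a ring D with bromine, ether oxygen, flavanyl group and benzyloxy group on four adjacent carbons, built by classical substitution, and its aryl ether bond must be made at an oxygen flanked by bromine and the flavanyl group. Under n-BuLi the α-hydrogen of the amide is acidic, and deprotonation would epimerise C3 or expel the β-aryloxide.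
- Comparison: mechanistically it exposes the most fragile stereocentres to strong base, where the chosen key step is neutral. In step count it is at best equal, because the work is moved into the preparation of A4.

**Alternative 3:** The cut is upper C4–C4a. The bond from C4 to ring D would be made first by lithiating the resorcinol bis(methoxymethyl) ether A6 between its oxygens and adding it to an aldehyde. Sc(OTf)3 would then ionise the carbinol A7, and ring A, tethered through O1–C2–C3, would attack para to its benzyloxy group (intramolecular Friedel–Crafts alkylation) to give the 4-arylflavan A8.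
- In favour: the position between the two oxygens is reached by the most reliable aromatic metalation, which is equal to or better than the chosen plan on that point. The acyclic precursor comes from the same aldol chemistry. Closure para to the benzyloxy group is favoured sterically and electronically, and the all-equatorial product is the stable one.
- Against: methoxymethyl ethers are labile to Lewis acids and an ortho acetal oxygen can trap the cation. The benzylic C2–O bond can ionise as well, which would scramble C2. Selectivity at C4 depends on the conformation of an acyclic cation. Ring D must afterwards be acylated and ring F closed, as in Alternative 1.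
- Comparison: for the upper half it is probably shorter than the chosen plan. Its cationic key step carries a risk similar to step 13 of the chosen plan. The attachment of the lower half at a crowded ring by organolithium chemistry is the weaker point.

Key step: step 15

Remark on the chemistry: the carbinol carbon of 21, the acetoacetate α-carbon of 22, the ketal carbons of 16 and 25, the hemiaminal carbon of 11 and the enol ether double bonds of 14, 15, 23 and 24 are taken as stereochemically inconsequential, because each becomes trigonal or is lost later. They are drawn without descriptor (21 as its expected major epimer).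

## Steps

Step 1
Reactants: 1 (R)-4-benzyl-1,3-oxazolidin-2-one; 2 benzyloxyacetyl chloride
Product: 3 (4R)-4-benzyl-3-[(benzyloxy)acetyl]-1,3-oxazolidin-2-one
Conditions: n-BuLi, THF, −78 °C; then 2, −78 → 0 °C
Reagents that add atoms: none
Why: N-acylation of the lithiated oxazolidinone by the acid chloride (loading of an Evans auxiliary); the stereocentre of 1 is not touched.

Step 2
Reactants: 3 (4R)-4-benzyl-3-[(benzyloxy)acetyl]-1,3-oxazolidin-2-one; 4 3,4,5-tris(benzyloxy)benzaldehyde
Product: 7 (4R)-4-benzyl-3-{(2R,3S)-2-(benzyloxy)-3-hydroxy-3-[3,4,5-tris(benzyloxy)phenyl]propanoyl}-1,3-oxazolidin-2-one, via Z-dibutylboron enolate 5 (not isolated), via dibutylboron aldolate 6 (not isolated)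
Conditions: Bu2BOTf, Et3N, CH2Cl2, −78 → 0 °C; 4, −78 → 0 °C; then pH 7 buffer, MeOH, H2O2, 0 °C
Reagents that add atoms: none
Why: Evans boron-mediated syn glycolate aldol reaction: the Z-enolate 5 reacts through a chair Zimmerman–Traxler transition state on the face away from the benzyl group of the (R)-auxiliary, which should set C2 (R) and C3 (S) together; the α-oxygen arrives as its benzyl ether, so the two oxygens are differentiated from the start.

Step 3
Reactants: 7 (4R)-4-benzyl-3-{(2R,3S)-2-(benzyloxy)-3-hydroxy-3-[3,4,5-tris(benzyloxy)phenyl]propanoyl}-1,3-oxazolidin-2-one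
Product: 8 (2R,3S)-2-(benzyloxy)-3-hydroxy-N-methoxy-N-methyl-3-[3,4,5-tris(benzyloxy)phenyl]propanamide
Conditions: MeNHOMe·HCl, AlMe3, CH2Cl2, −15 → 0 °C; aq. potassium sodium tartrate
Reagents that add atoms: N,O-dimethylhydroxylamine hydrochloride, CNOC.Cl
Why: Weinreb transamidation with the aluminium amide; the free β-hydroxyl binds aluminium and directs attack to the exocyclic carbonyl, the auxiliary 1 is recovered, and neither stereocentre is enolised.

Step 4
Reactants: 8 (2R,3S)-2-(benzyloxy)-3-hydroxy-N-methoxy-N-methyl-3-[3,4,5-tris(benzyloxy)phenyl]propanamide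
Product: 9 (2R,3S)-2-(benzyloxy)-3-[(tert-butyldimethylsilyl)oxy]-N-methoxy-N-methyl-3-[3,4,5-tris(benzyloxy)phenyl]propanamide
Conditions: TBSOTf, 2,6-lutidine, CH2Cl2, −78 → 0 °C
Reagents that add atoms: tert-butyldimethylsilyl trifluoromethanesulfonate, CC(C)(C)[Si](C)(C)OS(=O)(=O)C(F)(F)F
Why: Silylation of the hindered benzylic hydroxyl with the silyl triflate; the silyl ether later keeps the hydroxyl from adding to the ynone and from retro-aldol cleavage.

Step 5
Reactants: 9 (2R,3S)-2-(benzyloxy)-3-[(tert-butyldimethylsilyl)oxy]-N-methoxy-N-methyl-3-[3,4,5-tris(benzyloxy)phenyl]propanamide; 10 ethynylmagnesium bromide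
Product: 12 (4R,5S)-4-(benzyloxy)-5-[(tert-butyldimethylsilyl)oxy]-5-[3,4,5-tris(benzyloxy)phenyl]pent-1-yn-3-one, via bromomagnesium hemiaminal chelate 11 (not isolated)
Conditions: 10 (0.5 M in THF), THF, −20 → 0 °C; inverse quench into cold 1 M HCl
Reagents that add atoms: none
Why: Weinreb ketone synthesis; the chelate 11 persists until the quench, so a second addition cannot occur, and quenching into acid protonates the liberated amine before it can add to the ynone.

Step 6
Reactants: 13 methyl acetoacetate
Product: 14 methyl 3-[(trimethylsilyl)oxy]but-2-enoate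
Conditions: TMSCl, Et3N, hexane, rt
Reagents that add atoms: chlorotrimethylsilane, C[Si](C)(C)Cl
Why: Soft enolisation and O-silylation of the β-ketoester (first stage of the Chan diene synthesis).

Step 7
Reactants: 14 methyl 3-[(trimethylsilyl)oxy]but-2-enoate
Product: 15 1-methoxy-1,3-bis[(trimethylsilyl)oxy]buta-1,3-diene
Conditions: LiN(i-Pr)2, THF, −78 °C; TMSCl, −78 °C → rt
Reagents that add atoms: chlorotrimethylsilane, C[Si](C)(C)Cl
Why: γ-Deprotonation of the silyloxy enoate and O-silylation of the ester dienolate (second stage of the Chan diene synthesis).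

Step 8
Reactants: 12 (4R,5S)-4-(benzyloxy)-5-[(tert-butyldimethylsilyl)oxy]-5-[3,4,5-tris(benzyloxy)phenyl]pent-1-yn-3-one; 15 1-methoxy-1,3-bis[(trimethylsilyl)oxy]buta-1,3-diene
Product: 17 (2R,3S)-2-(benzyloxy)-3-[(tert-butyldimethylsilyl)oxy]-1-(2,4-dihydroxyphenyl)-3-[3,4,5-tris(benzyloxy)phenyl]propan-1-one, via cyclohexadiene ketal cycloadduct 16 (not isolated)
Conditions: 15 (2 equiv), toluene, rt → 60 °C; then 0.5 M HCl, THF, 0 °C
Reagents that add atoms: none
Why: Diels–Alder benzannulation of a 1-alkoxy-1,3-bis(silyloxy)diene with an acetylenic ketone, here building ring A: the CH2 terminus of 15 bonds to the β-carbon of 12 and the ketene acetal carbon to the α-carbon, and acid removes methanol and the silyl groups; no stereocentre is formed, and the step rehearses the key step on the unhindered diene.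

Step 9
Reactants: 17 (2R,3S)-2-(benzyloxy)-3-[(tert-butyldimethylsilyl)oxy]-1-(2,4-dihydroxyphenyl)-3-[3,4,5-tris(benzyloxy)phenyl]propan-1-one
Product: 18 (2R,3S)-2-(benzyloxy)-1-[4-(benzyloxy)-2-hydroxyphenyl]-3-[(tert-butyldimethylsilyl)oxy]-3-[3,4,5-tris(benzyloxy)phenyl]propan-1-one
Conditions: BnBr (1.05 equiv), K2CO3, DMF, 0 °C → rt
Reagents that add atoms: benzyl bromide, BrCc1ccccc1
Why: Williamson etherification selective for the non-chelated para hydroxyl, which is the more acidic one, while the ortho hydroxyl is held in a hydrogen bond to the ketone; mild carbonate at room temperature should not enolise the α-benzyloxy ketone.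

Step 10
Reactants: 18 (2R,3S)-2-(benzyloxy)-1-[4-(benzyloxy)-2-hydroxyphenyl]-3-[(tert-butyldimethylsilyl)oxy]-3-[3,4,5-tris(benzyloxy)phenyl]propan-1-one
Product: 19 (2R,3S)-2-(benzyloxy)-1-[4-(benzyloxy)-2-hydroxyphenyl]-3-hydroxy-3-[3,4,5-tris(benzyloxy)phenyl]propan-1-one
Conditions: HF·pyridine, pyridine, THF, 0 °C → rt
Reagents that add atoms: none
Why: Fluoride desilylation under buffered, slightly acidic conditions, which avoids the retro-aldol and epimerisation pathways that a basic fluoride source would open.

Step 11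
Reactants: 19 (2R,3S)-2-(benzyloxy)-1-[4-(benzyloxy)-2-hydroxyphenyl]-3-hydroxy-3-[3,4,5-tris(benzyloxy)phenyl]propan-1-one
Product: 20 (2R,3R)-3,7-bis(benzyloxy)-2-[3,4,5-tris(benzyloxy)phenyl]-2,3-dihydro-4H-chromen-4-one
Conditions: PPh3, DIAD, THF (0.01 M), 0 °C → rt
Reagents that add atoms: none
Why: Intramolecular Mitsunobu etherification (6-exo-tet): the chelated phenol displaces the activated benzylic oxygen with inversion, which turns the (3S) carbinol into C2 (R) of ring C, trans to the C3 benzyloxy group.

Step 12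
Reactants: 20 (2R,3R)-3,7-bis(benzyloxy)-2-[3,4,5-tris(benzyloxy)phenyl]-2,3-dihydro-4H-chromen-4-one
Product: 21 (2R,3S,4R)-3,7-bis(benzyloxy)-2-[3,4,5-tris(benzyloxy)phenyl]-3,4-dihydro-2H-chromen-4-ol
Conditions: NaBH4, CeCl3·7H2O, MeOH/THF (1:1), −20 °C
Reagents that add atoms: none
Why: Luche reduction of the aryl ketone; the cerium salt keeps the medium from becoming basic enough to open ring C, the hydroxyl is expected mainly trans to the C3 benzyloxy group, and the carbinol configuration is irrelevant because the centre is ionised in the next step.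

Step 13
Reactants: 21 (2R,3S,4R)-3,7-bis(benzyloxy)-2-[3,4,5-tris(benzyloxy)phenyl]-3,4-dihydro-2H-chromen-4-ol; 13 methyl acetoacetate
Product: 22 methyl 2-{(2R,3S,4R)-3,7-bis(benzyloxy)-2-[3,4,5-tris(benzyloxy)phenyl]-3,4-dihydro-2H-chromen-4-yl}-3-oxobutanoate
Conditions: Sc(OTf)3 (10 mol %), 13 (5 equiv), CH2Cl2, 0 °C → rt
Reagents that add atoms: none
Why: Lewis-acid-catalysed dehydrative alkylation of a 1,3-dicarbonyl compound by a benzylic alcohol (SN1): the C4 cation, stabilised by the ortho ring oxygen and the para benzyloxy group, should be captured by the enol of 13 at its central carbon on the face opposite the C3 benzyloxy group, setting C4 in the 3,4-trans (2,4-cis) arrangement; excess 13 suppresses arylation by ring A, and the new α-carbon is an inconsequential mixture.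

Step 14
Reactants: 22 methyl 2-{(2R,3S,4R)-3,7-bis(benzyloxy)-2-[3,4,5-tris(benzyloxy)phenyl]-3,4-dihydro-2H-chromen-4-yl}-3-oxobutanoate
Product: 24 (2R,3S,4S)-3,7-bis(benzyloxy)-4-{1-methoxy-1,3-bis[(trimethylsilyl)oxy]buta-1,3-dien-2-yl}-2-[3,4,5-tris(benzyloxy)phenyl]-3,4-dihydro-2H-chromene, via trimethylsilyl enol ether 23 (not isolated)
Conditions: LiN(i-Pr)2 (1.1 equiv), THF, −78 °C; TMSCl, → 0 °C; LiN(i-Pr)2 (1.2 equiv), −78 °C; TMSCl, → 0 °C; hexane, filtration under Ar
Reagents that add atoms: chlorotrimethylsilane, C[Si](C)(C)Cl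
Why: The two stages of the Chan diene synthesis run in one flask: O-silylation of the ketoester enolate gives 23, whose γ-methyl group is then deprotonated and the ester dienolate O-silylated; no flavan stereocentre is α to an acidifying group, and 24 is used crude because it is sensitive to moisture.

Step 15
Reactants: 24 (2R,3S,4S)-3,7-bis(benzyloxy)-4-{1-methoxy-1,3-bis[(trimethylsilyl)oxy]buta-1,3-dien-2-yl}-2-[3,4,5-tris(benzyloxy)phenyl]-3,4-dihydro-2H-chromene; 12 (4R,5S)-4-(benzyloxy)-5-[(tert-butyldimethylsilyl)oxy]-5-[3,4,5-tris(benzyloxy)phenyl]pent-1-yn-3-one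
Product: 26 (2R,3S)-2-(benzyloxy)-1-{3-[(2R,3S,4S)-3,7-bis(benzyloxy)-2-(3,4,5-tris(benzyloxy)phenyl)-3,4-dihydro-2H-chromen-4-yl]-2,4-dihydroxyphenyl}-3-[(tert-butyldimethylsilyl)oxy]-3-[3,4,5-tris(benzyloxy)phenyl]propan-1-one, via cyclohexadiene ketal cycloadduct 25 (not isolated)
Conditions: 24 (1.5 equiv), toluene, rt → 70 °C, Ar; then 0.5 M HCl, THF, 0 °C
Reagents that add atoms: none
Why: Thermal Diels–Alder cycloaddition of an electron-rich 1-alkoxy-1,3-bis(silyloxy)diene to an acetylenic ketone followed by aromatisation, the known route from Chan- and Brassard-type dienes to acylresorcinols. The terminal CH2 of 24 (future C6), which carries the largest HOMO coefficient, bonds first to the β-carbon of 12 (future C5), and the ketene acetal carbon (future C8a) then bonds to the α-carbon (future C4a) in a concerted but strongly asynchronous [4+2] that gives the cyclohexa-1,4-diene ketal 25. On acidic work-up the silyl ketal oxygen is desilylated, the hemiketal expels methanol, loss of a C6 proton aromatises the ring and the second silyl ether is hydrolysed, so that 26 carries free hydroxyls on C8a and C7. Ring D is closed by an intermolecular cycloaddition in which both ring bonds form in the same step, not by cyclisation of a tether. No stereocentre is created: the ketal carbon of 25 becomes aromatic, and the configurations at upper C2, C3 and C4 and at the two side-chain carbons are carried through unchanged. The selectivity needed is regiochemical and is secured by the matched polarisation of the two partners; the reverse orientation would put the acyl group meta to both oxygens. Heating in toluene without Lewis acid or base should keep the α-benzyloxy ketone from epimerising and the benzylic C4 bond from ionising, and 24 is used in excess because its hydrolysis on work-up returns 22 for reuse.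

Step 16
Reactants: 26 (2R,3S)-2-(benzyloxy)-1-{3-[(2R,3S,4S)-3,7-bis(benzyloxy)-2-(3,4,5-tris(benzyloxy)phenyl)-3,4-dihydro-2H-chromen-4-yl]-2,4-dihydroxyphenyl}-3-[(tert-butyldimethylsilyl)oxy]-3-[3,4,5-tris(benzyloxy)phenyl]propan-1-one
Product: 27 (2R,3S)-2-(benzyloxy)-1-{3-[(2R,3S,4S)-3,7-bis(benzyloxy)-2-(3,4,5-tris(benzyloxy)phenyl)-3,4-dihydro-2H-chromen-4-yl]-2,4-dihydroxyphenyl}-3-hydroxy-3-[3,4,5-tris(benzyloxy)phenyl]propan-1-one
Conditions: HF·pyridine, pyridine, THF, 0 °C → rt
Reagents that add atoms: none
Why: Buffered fluoride desilylation as in step 10; the β-hydroxy ketone is released without base, so neither retro-aldol cleavage nor epimerisation of the α-carbon is expected.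

Step 17
Reactants: 27 (2R,3S)-2-(benzyloxy)-1-{3-[(2R,3S,4S)-3,7-bis(benzyloxy)-2-(3,4,5-tris(benzyloxy)phenyl)-3,4-dihydro-2H-chromen-4-yl]-2,4-dihydroxyphenyl}-3-hydroxy-3-[3,4,5-tris(benzyloxy)phenyl]propan-1-one
Product: 28 (2R,3R)-3-(benzyloxy)-8-[(2R,3S,4S)-3,7-bis(benzyloxy)-2-(3,4,5-tris(benzyloxy)phenyl)-3,4-dihydro-2H-chromen-4-yl]-7-hydroxy-2-[3,4,5-tris(benzyloxy)phenyl]-2,3-dihydro-4H-chromen-4-one
Conditions: PPh3, DIAD, THF (0.005 M), 0 °C → rt
Reagents that add atoms: none
Why: Intramolecular Mitsunobu etherification (6-exo-tet) as in step 11: the chelated C8a phenol displaces the activated benzylic oxygen with inversion, giving lower C2 (R) trans to C3; the C7 hydroxyl cannot reach the carbinol of its own molecule and is shielded by the flavanyl group, and high dilution disfavours its intermolecular reaction.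

Step 18
Reactants: 28 (2R,3R)-3-(benzyloxy)-8-[(2R,3S,4S)-3,7-bis(benzyloxy)-2-(3,4,5-tris(benzyloxy)phenyl)-3,4-dihydro-2H-chromen-4-yl]-7-hydroxy-2-[3,4,5-tris(benzyloxy)phenyl]-2,3-dihydro-4H-chromen-4-one
Product: 29 (2R,3R)-3,7-dihydroxy-8-[(2R,3S,4S)-3,7-dihydroxy-2-(3,4,5-trihydroxyphenyl)-3,4-dihydro-2H-chromen-4-yl]-2-(3,4,5-trihydroxyphenyl)-2,3-dihydro-4H-chromen-4-one
Conditions: H2 (1 atm), Pd(OH)2/C, THF/MeOH (1:1), rt; filtration and concentration under Ar
Reagents that add atoms: none
Why: Catalytic hydrogenolysis of the nine benzyl ethers under neutral conditions; the aryl ketone, the cyclic benzylic ethers and the interflavanyl bond react far more slowly than acyclic benzyl ethers, and the air-sensitive polyphenol is handled under argon.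

## Compound list

1 | (R)-4-benzyl-1,3-oxazolidin-2-one | O=C1N[C@H](Cc2ccccc2)CO1 | starting material
2 | benzyloxyacetyl chloride | O=C(Cl)COCc1ccccc1 | starting material
3 | (4R)-4-benzyl-3-[(benzyloxy)acetyl]-1,3-oxazolidin-2-one | O=C(COCc1ccccc1)N1[C@H](Cc2ccccc2)COC1=O | intermediate
4 | 3,4,5-tris(benzyloxy)benzaldehyde | O=Cc1cc(OCc2ccccc2)c(OCc2ccccc2)c(OCc2ccccc2)c1 | starting material
5 | Z-dibutylboron enolate of 3 | CCCCB(CCCC)O/C(=C\OCc1ccccc1)N1[C@H](Cc2ccccc2)COC1=O | intermediate (not isolated)
6 | dibutylboron aldolate, O-boryl derivative of 7 | O=C([C@H](OCc1ccccc1)[C@@H](OB(CCCC)CCCC)c1cc(OCc2ccccc2)c(OCc2ccccc2)c(OCc2ccccc2)c1)N1[C@H](Cc2ccccc2)COC1=O | intermediate (not isolated)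
7 | (4R)-4-benzyl-3-{(2R,3S)-2-(benzyloxy)-3-hydroxy-3-[3,4,5-tris(benzyloxy)phenyl]propanoyl}-1,3-oxazolidin-2-one | O=C([C@H](OCc1ccccc1)[C@@H](O)c1cc(OCc2ccccc2)c(OCc2ccccc2)c(OCc2ccccc2)c1)N1[C@H](Cc2ccccc2)COC1=O | intermediate
8 | (2R,3S)-2-(benzyloxy)-3-hydroxy-N-methoxy-N-methyl-3-[3,4,5-tris(benzyloxy)phenyl]propanamide | CON(C)C(=O)[C@H](OCc1ccccc1)[C@@H](O)c1cc(OCc2ccccc2)c(OCc2ccccc2)c(OCc2ccccc2)c1 | intermediate
9 | (2R,3S)-2-(benzyloxy)-3-[(tert-butyldimethylsilyl)oxy]-N-methoxy-N-methyl-3-[3,4,5-tris(benzyloxy)phenyl]propanamide | CON(C)C(=O)[C@H](OCc1ccccc1)[C@@H](O[Si](C)(C)C(C)(C)C)c1cc(OCc2ccccc2)c(OCc2ccccc2)c(OCc2ccccc2)c1 | intermediate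
10 | ethynylmagnesium bromide | C#C[Mg]Br | starting material
11 | bromomagnesium salt of the tetrahedral N-methoxy-N-methyl hemiaminal from 9 and 10 (hemiaminal carbon undefined) | C#CC(O[Mg]Br)(N(C)OC)[C@H](OCc1ccccc1)[C@@H](O[Si](C)(C)C(C)(C)C)c1cc(OCc2ccccc2)c(OCc2ccccc2)c(OCc2ccccc2)c1 | intermediate (not isolated)
12 | (4R,5S)-4-(benzyloxy)-5-[(tert-butyldimethylsilyl)oxy]-5-[3,4,5-tris(benzyloxy)phenyl]pent-1-yn-3-one | C#CC(=O)[C@H](OCc1ccccc1)[C@@H](O[Si](C)(C)C(C)(C)C)c1cc(OCc2ccccc2)c(OCc2ccccc2)c(OCc2ccccc2)c1 | intermediate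
13 | methyl acetoacetate (methyl 3-oxobutanoate) | COC(=O)CC(C)=O | starting material
14 | methyl 3-[(trimethylsilyl)oxy]but-2-enoate (E/Z mixture) | COC(=O)C=C(C)O[Si](C)(C)C | intermediate
15 | 1-methoxy-1,3-bis[(trimethylsilyl)oxy]buta-1,3-diene (ketene acetal geometry undefined) | C=C(O[Si](C)(C)C)C=C(OC)O[Si](C)(C)C | intermediate
16 | (2R,3S)-2-(benzyloxy)-3-[(tert-butyldimethylsilyl)oxy]-1-{6-methoxy-4,6-bis[(trimethylsilyl)oxy]cyclohexa-1,4-dien-1-yl}-3-[3,4,5-tris(benzyloxy)phenyl]propan-1-one (ketal carbon undefined) | COC1(O[Si](C)(C)C)C=C(O[Si](C)(C)C)CC=C1C(=O)[C@H](OCc1ccccc1)[C@@H](O[Si](C)(C)C(C)(C)C)c1cc(OCc2ccccc2)c(OCc2ccccc2)c(OCc2ccccc2)c1 | intermediate (not isolated)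
17 | (2R,3S)-2-(benzyloxy)-3-[(tert-butyldimethylsilyl)oxy]-1-(2,4-dihydroxyphenyl)-3-[3,4,5-tris(benzyloxy)phenyl]propan-1-one | O=C(c1ccc(O)cc1O)[C@H](OCc1ccccc1)[C@@H](O[Si](C)(C)C(C)(C)C)c1cc(OCc2ccccc2)c(OCc2ccccc2)c(OCc2ccccc2)c1 | intermediate
18 | (2R,3S)-2-(benzyloxy)-1-[4-(benzyloxy)-2-hydroxyphenyl]-3-[(tert-butyldimethylsilyl)oxy]-3-[3,4,5-tris(benzyloxy)phenyl]propan-1-one | O=C(c1ccc(OCc2ccccc2)cc1O)[C@H](OCc1ccccc1)[C@@H](O[Si](C)(C)C(C)(C)C)c1cc(OCc2ccccc2)c(OCc2ccccc2)c(OCc2ccccc2)c1 | intermediate
19 | (2R,3S)-2-(benzyloxy)-1-[4-(benzyloxy)-2-hydroxyphenyl]-3-hydroxy-3-[3,4,5-tris(benzyloxy)phenyl]propan-1-one | O=C(c1ccc(OCc2ccccc2)cc1O)[C@H](OCc1ccccc1)[C@@H](O)c1cc(OCc2ccccc2)c(OCc2ccccc2)c(OCc2ccccc2)c1 | intermediate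
20 | (2R,3R)-3,7-bis(benzyloxy)-2-[3,4,5-tris(benzyloxy)phenyl]-2,3-dihydro-4H-chromen-4-one (2,3-trans) | O=C1c2ccc(OCc3ccccc3)cc2O[C@H](c2cc(OCc3ccccc3)c(OCc3ccccc3)c(OCc3ccccc3)c2)[C@H]1OCc1ccccc1 | intermediate
21 | (2R,3S,4R)-3,7-bis(benzyloxy)-2-[3,4,5-tris(benzyloxy)phenyl]-3,4-dihydro-2H-chromen-4-ol (expected major 2,3-trans-3,4-trans epimer; the C4 epimer serves equally) | O[C@@H]1c2ccc(OCc3ccccc3)cc2O[C@H](c2cc(OCc3ccccc3)c(OCc3ccccc3)c(OCc3ccccc3)c2)[C@H]1OCc1ccccc1 | intermediate
22 | methyl 2-{(2R,3S,4R)-3,7-bis(benzyloxy)-2-[3,4,5-tris(benzyloxy)phenyl]-3,4-dihydro-2H-chromen-4-yl}-3-oxobutanoate (2,3-trans-3,4-trans; both epimers at the butanoate C2) | COC(=O)C(C(C)=O)[C@@H]1c2ccc(OCc3ccccc3)cc2O[C@H](c2cc(OCc3ccccc3)c(OCc3ccccc3)c(OCc3ccccc3)c2)[C@H]1OCc1ccccc1 | intermediate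
23 | methyl 2-{(2R,3S,4S)-3,7-bis(benzyloxy)-2-[3,4,5-tris(benzyloxy)phenyl]-3,4-dihydro-2H-chromen-4-yl}-3-[(trimethylsilyl)oxy]but-2-enoate (double bond geometry undefined) | COC(=O)C(=C(C)O[Si](C)(C)C)[C@@H]1c2ccc(OCc3ccccc3)cc2O[C@H](c2cc(OCc3ccccc3)c(OCc3ccccc3)c(OCc3ccccc3)c2)[C@H]1OCc1ccccc1 | intermediate (not isolated)
24 | (2R,3S,4S)-3,7-bis(benzyloxy)-4-{1-methoxy-1,3-bis[(trimethylsilyl)oxy]buta-1,3-dien-2-yl}-2-[3,4,5-tris(benzyloxy)phenyl]-3,4-dihydro-2H-chromene (ketene acetal geometry undefined) | C=C(O[Si](C)(C)C)C(=C(OC)O[Si](C)(C)C)[C@@H]1c2ccc(OCc3ccccc3)cc2O[C@H](c2cc(OCc3ccccc3)c(OCc3ccccc3)c(OCc3ccccc3)c2)[C@H]1OCc1ccccc1 | intermediate (key-step precursor)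
25 | cyclohexa-1,4-diene ketal from 24 and 12: 6-methoxy-4,6-bis[(trimethylsilyl)oxy]cyclohexa-1,4-dien-1-yl ketone carrying the flavan-4-yl group on C5 (ketal carbon undefined) | COC1(O[Si](C)(C)C)C([C@@H]2c3ccc(OCc4ccccc4)cc3O[C@H](c3cc(OCc4ccccc4)c(OCc4ccccc4)c(OCc4ccccc4)c3)[C@H]2OCc2ccccc2)=C(O[Si](C)(C)C)CC=C1C(=O)[C@H](OCc1ccccc1)[C@@H](O[Si](C)(C)C(C)(C)C)c1cc(OCc2ccccc2)c(OCc2ccccc2)c(OCc2ccccc2)c1 | intermediate (not isolated)
26 | (2R,3S)-2-(benzyloxy)-1-{3-[(2R,3S,4S)-3,7-bis(benzyloxy)-2-(3,4,5-tris(benzyloxy)phenyl)-3,4-dihydro-2H-chromen-4-yl]-2,4-dihydroxyphenyl}-3-[(tert-butyldimethylsilyl)oxy]-3-[3,4,5-tris(benzyloxy)phenyl]propan-1-one | O=C(c1ccc(O)c([C@@H]2c3ccc(OCc4ccccc4)cc3O[C@H](c3cc(OCc4ccccc4)c(OCc4ccccc4)c(OCc4ccccc4)c3)[C@H]2OCc2ccccc2)c1O)[C@H](OCc1ccccc1)[C@@H](O[Si](C)(C)C(C)(C)C)c1cc(OCc2ccccc2)c(OCc2ccccc2)c(OCc2ccccc2)c1 | intermediate (key-step product)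
27 | (2R,3S)-2-(benzyloxy)-1-{3-[(2R,3S,4S)-3,7-bis(benzyloxy)-2-(3,4,5-tris(benzyloxy)phenyl)-3,4-dihydro-2H-chromen-4-yl]-2,4-dihydroxyphenyl}-3-hydroxy-3-[3,4,5-tris(benzyloxy)phenyl]propan-1-one | O=C(c1ccc(O)c([C@@H]2c3ccc(OCc4ccccc4)cc3O[C@H](c3cc(OCc4ccccc4)c(OCc4ccccc4)c(OCc4ccccc4)c3)[C@H]2OCc2ccccc2)c1O)[C@H](OCc1ccccc1)[C@@H](O)c1cc(OCc2ccccc2)c(OCc2ccccc2)c(OCc2ccccc2)c1 | intermediate
28 | (2R,3R)-3-(benzyloxy)-8-[(2R,3S,4S)-3,7-bis(benzyloxy)-2-(3,4,5-tris(benzyloxy)phenyl)-3,4-dihydro-2H-chromen-4-yl]-7-hydroxy-2-[3,4,5-tris(benzyloxy)phenyl]-2,3-dihydro-4H-chromen-4-one | O=C1c2ccc(O)c([C@@H]3c4ccc(OCc5ccccc5)cc4O[C@H](c4cc(OCc5ccccc5)c(OCc5ccccc5)c(OCc5ccccc5)c4)[C@H]3OCc3ccccc3)c2O[C@H](c2cc(OCc3ccccc3)c(OCc3ccccc3)c(OCc3ccccc3)c2)[C@H]1OCc1ccccc1 | intermediate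
29 | (2R,3R)-3,7-dihydroxy-8-[(2R,3S,4S)-3,7-dihydroxy-2-(3,4,5-trihydroxyphenyl)-3,4-dihydro-2H-chromen-4-yl]-2-(3,4,5-trihydroxyphenyl)-2,3-dihydro-4H-chromen-4-one | O=C1c2ccc(O)c([C@@H]3c4ccc(O)cc4O[C@H](c4cc(O)c(O)c(O)c4)[C@H]3O)c2O[C@H](c2cc(O)c(O)c(O)c2)[C@H]1O | target

## Step count and least certain steps

Total: 18 steps. Longest linear sequence: 16 steps (steps 1–5 and 8–18). Steps 6 and 7 form a two-step side branch.

**Step 15 (key step).** The cycloaddition is most likely to be slowed by the crowding around the central diene carbon and the fully substituted ketene acetal terminus. Protodesilylation of 24 by traces of moisture or oligomerisation of the terminal ynone would then overtake ring formation, or bond formation would stop after the first (Michael-type) bond. The fallback is a Friedel–Crafts union with a blocked ring and sets out from 17 and 21. Bromination of 17 with N-bromosuccinimide (CH2Cl2, −78 °C) at the position para to the chelated hydroxyl should give the bromo ketone F1. Sc(OTf)3-catalysed reaction of 21 with F1 then leaves the C4 cation only the position between the two hydroxyls, giving the bromo analogue of the key product F2. Radical debromination (Bu3SnH, AIBN, toluene, 80 °C) comes back to the route at 26.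

**Step 14.** The most likely failure is incomplete enolisation next to the congested carbon in the first stage, or hydrolysis of the bis(trimethylsilyl) diene during the solvent change, so that 24 carries 22 and 23 with it. The fallback changes the diene to one with an isolable precursor and sets out from 22. TBSOTf and Et3N (CH2Cl2, 0 °C) should give the tert-butyldimethylsilyl enol ether F3, which can be purified. A single deprotonation and silylation (LiN(i-Pr)2, TMSCl, THF, −78 °C) gives the mixed diene F4. Cycloaddition with 12 in toluene gives the cyclohexadiene ketal F5. Treating crude F5 with HF·pyridine aromatises it and removes all three silyl groups, which comes back to the route at 27.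

**Step 13.** The most likely failure is capture of the C4 cation by ring A of a second molecule (self-arylation and oligomers), because the enol of 13 is a modest nucleophile, together with loss of facial selectivity at C4 under reversible conditions. The fallback is a Mukaiyama-type alkylation and sets out from 21. Acetylation (Ac2O, pyridine) gives the C4 acetate F6. Ionisation with catalytic TMSOTf in CH2Cl2 at −78 °C in the presence of the silyl enol ether 14, a far stronger carbon nucleophile than any arene present, should give 22, where the route is rejoined.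

**Step 17.** The chelated phenol, flanked on both sides, is a poor nucleophile, so the activated carbinol may eliminate or be captured by the hydrazide, or the free C7 hydroxyl of another molecule may form an ether. The fallback is an ionic closure under thermodynamic control and sets out from 27. Catalytic TsOH·H2O in dilute CH2Cl2 ionises the benzylic carbinol, and the chelated phenol closes ring F through the cation. The 2,3-trans isomer is the more stable one and a cis isomer can revert through the same cation, so the route is rejoined at 28 without any compound outside it (entry F0).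

## Further compounds

F1 | step 15 | (2R,3S)-2-(benzyloxy)-1-(5-bromo-2,4-dihydroxyphenyl)-3-[(tert-butyldimethylsilyl)oxy]-3-[3,4,5-tris(benzyloxy)phenyl]propan-1-one | O=C(c1cc(Br)c(O)cc1O)[C@H](OCc1ccccc1)[C@@H](O[Si](C)(C)C(C)(C)C)c1cc(OCc2ccccc2)c(OCc2ccccc2)c(OCc2ccccc2)c1
F2 | step 15 | 5-bromo analogue of 26 (bromine on the ring D carbon para to the chelated hydroxyl) | O=C(c1cc(Br)c(O)c([C@@H]2c3ccc(OCc4ccccc4)cc3O[C@H](c3cc(OCc4ccccc4)c(OCc4ccccc4)c(OCc4ccccc4)c3)[C@H]2OCc2ccccc2)c1O)[C@H](OCc1ccccc1)[C@@H](O[Si](C)(C)C(C)(C)C)c1cc(OCc2ccccc2)c(OCc2ccccc2)c(OCc2ccccc2)c1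
F3 | step 14 | methyl 2-{(2R,3S,4S)-3,7-bis(benzyloxy)-2-[3,4,5-tris(benzyloxy)phenyl]-3,4-dihydro-2H-chromen-4-yl}-3-[(tert-butyldimethylsilyl)oxy]but-2-enoate | COC(=O)C(=C(C)O[Si](C)(C)C(C)(C)C)[C@@H]1c2ccc(OCc3ccccc3)cc2O[C@H](c2cc(OCc3ccccc3)c(OCc3ccccc3)c(OCc3ccccc3)c2)[C@H]1OCc1ccccc1
F4 | step 14 | (2R,3S,4S)-3,7-bis(benzyloxy)-4-{3-[(tert-butyldimethylsilyl)oxy]-1-methoxy-1-[(trimethylsilyl)oxy]buta-1,3-dien-2-yl}-2-[3,4,5-tris(benzyloxy)phenyl]-3,4-dihydro-2H-chromene | C=C(O[Si](C)(C)C(C)(C)C)C(=C(OC)O[Si](C)(C)C)[C@@H]1c2ccc(OCc3ccccc3)cc2O[C@H](c2cc(OCc3ccccc3)c(OCc3ccccc3)c(OCc3ccccc3)c2)[C@H]1OCc1ccccc1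
F5 | step 14 | cyclohexa-1,4-diene ketal from F4 and 12 (ketal carbon undefined) | COC1(O[Si](C)(C)C)C([C@@H]2c3ccc(OCc4ccccc4)cc3O[C@H](c3cc(OCc4ccccc4)c(OCc4ccccc4)c(OCc4ccccc4)c3)[C@H]2OCc2ccccc2)=C(O[Si](C)(C)C(C)(C)C)CC=C1C(=O)[C@H](OCc1ccccc1)[C@@H](O[Si](C)(C)C(C)(C)C)c1cc(OCc2ccccc2)c(OCc2ccccc2)c(OCc2ccccc2)c1
F6 | step 13 | (2R,3R,4R)-3,7-bis(benzyloxy)-2-[3,4,5-tris(benzyloxy)phenyl]-3,4-dihydro-2H-chromen-4-yl acetate | CC(=O)O[C@@H]1c2ccc(OCc3ccccc3)cc2O[C@H](c2cc(OCc3ccccc3)c(OCc3ccccc3)c(OCc3ccccc3)c2)[C@H]1OCc1ccccc1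
F0 | step 17 | none | none
A1 | alternative 1 | 5-(benzyloxy)-2-{[2,6-bis(methoxymethoxy)phenyl](hydroxy)methyl}phenol (carbinol carbon undefined) | COCOc1cccc(OCOC)c1C(O)c1ccc(OCc2ccccc2)cc1O
A2 | alternative 1 | benzyl(dimethyl){(E)-2-[3,4,5-tris(benzyloxy)phenyl]ethenyl}silane | C[Si](C)(Cc1ccccc1)/C=C/c1cc(OCc2ccccc2)c(OCc2ccccc2)c(OCc2ccccc2)c1
A3 | alternative 1 | 2,3-trans-3,4-trans 7-(benzyloxy)-3-[benzyl(dimethyl)silyl]-4-[2,6-bis(methoxymethoxy)phenyl]-2-[3,4,5-tris(benzyloxy)phenyl]chromane | COCOc1cccc(OCOC)c1[C@@H]1c2ccc(OCc3ccccc3)cc2O[C@H](c2cc(OCc3ccccc3)c(OCc3ccccc3)c(OCc3ccccc3)c2)[C@H]1[Si](C)(C)Cc1ccccc1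
A4 | alternative 2 | (2R,3R)-2-(benzyloxy)-3-{3-(benzyloxy)-6-bromo-2-[(2R,3S,4S)-3,7-bis(benzyloxy)-2-(3,4,5-tris(benzyloxy)phenyl)-3,4-dihydro-2H-chromen-4-yl]phenoxy}-N-methoxy-N-methyl-3-[3,4,5-tris(benzyloxy)phenyl]propanamide | CON(C)C(=O)[C@H](OCc1ccccc1)[C@H](Oc1c(Br)ccc(OCc2ccccc2)c1[C@@H]1c2ccc(OCc3ccccc3)cc2O[C@H](c2cc(OCc3ccccc3)c(OCc3ccccc3)c(OCc3ccccc3)c2)[C@H]1OCc1ccccc1)c1cc(OCc2ccccc2)c(OCc2ccccc2)c(OCc2ccccc2)c1
A5 | alternative 2 | fully benzylated target (7-O-benzyl ether of 28) | O=C1c2ccc(OCc5ccccc5)c([C@@H]3c4ccc(OCc5ccccc5)cc4O[C@H](c4cc(OCc5ccccc5)c(OCc5ccccc5)c(OCc5ccccc5)c4)[C@H]3OCc3ccccc3)c2O[C@H](c2cc(OCc5ccccc5)c(OCc5ccccc5)c(OCc5ccccc5)c2)[C@H]1OCc1ccccc1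
A6 | alternative 3 | 1,3-bis(methoxymethoxy)benzene | COCOc1cccc(OCOC)c1
A7 | alternative 3 | 2-(benzyloxy)-3-[3-(benzyloxy)phenoxy]-1-[2,6-bis(methoxymethoxy)phenyl]-3-[3,4,5-tris(benzyloxy)phenyl]propan-1-ol (carbinol carbon undefined; the other two centres as in A8) | COCOc1cccc(OCOC)c1C(O)[C@H](OCc1ccccc1)[C@H](Oc1cccc(OCc2ccccc2)c1)c1cc(OCc2ccccc2)c(OCc2ccccc2)c(OCc2ccccc2)c1
A8 | alternative 3 | 2,3-trans-3,4-trans 3,7-bis(benzyloxy)-4-[2,6-bis(methoxymethoxy)phenyl]-2-[3,4,5-tris(benzyloxy)phenyl]chromane | COCOc1cccc(OCOC)c1[C@@H]1c2ccc(OCc3ccccc3)cc2O[C@H](c2cc(OCc3ccccc3)c(OCc3ccccc3)c(OCc3ccccc3)c2)[C@H]1OCc1ccccc1
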